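**Plan**
- The target is read as (−)-epicatechin 3-O-gallate-(4β→8)-(−)-epigallocatechin 3-O-gallate. Retrosynthesis removes fifteen benzyl groups and the lower C3 gallate, then cuts lower O1–C2, then the upper C4–lower C8 aryl bond, then the ArCH2–C(sp) bond of the side chain.
- Enabling feature: in the lower pyran (F) ring, O1–C2 is benzylic to the pyrogallol (E) ring and the C2 aryl is cis to the C3 oxygen. O1 sits on D-ring carbon C8a, between C8 (which carries the upper unit) and C4a (which carries the C4 methylene). A single free phenol there can therefore open a cis-epoxide at its benzylic carbon.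
- Forward: rings A/C/B come intact from (−)-epicatechin (benzylation, C4 activation, galloylation). The D ring comes from 3,5-bis(benzyloxy)phenol, which receives an ortho propargyl chain by ortho-quinone methide alkynylation. The two halves are joined at C4 by Friedel–Crafts arylation.
- The alkyne is then semihydrogenated to the Z-alkene and epoxidised, the F ring is closed last by 6-endo phenol opening, and galloylation and hydrogenolysis finish the route.
- Stereochemistry: upper C2/C3 come from (−)-epicatechin; upper C4 from attack anti to the C2 aryl and C3 gallate; lower C3 from the (S,S)-Mn(salen) epoxidation; lower C2 from inversion in the ring closure.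

Key step: step 14

Remark: the face selectivity of the Mn(salen) catalyst is assigned by analogy with simple cis-β-alkylstyrenes, for which the (S,S)-complex gives the (1S,2R)-type cis-epoxide; the enantiomeric complex would be used if the large substrate responded in the opposite sense.

**Route**

Step 1
Reactants: 1 (−)-epicatechin
Product: 2 5,7,3′,4′-tetra-O-benzyl-(−)-epicatechin
Conditions: BnBr (4.4 equiv), K2CO3, DMF, 0 °C → rt, argon
Reagents that add atoms: benzyl bromide, BrCc1ccccc1
Why: Williamson etherification in which carbonate deprotonates only the four phenols, so the secondary C3 alcohol stays free and C2/C3 are not touched.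

Step 2
Reactants: 2 5,7,3′,4′-tetra-O-benzyl-(−)-epicatechin
Product: 3 5,7,3′,4′-tetra-O-benzyl-4β-(2-ethoxyethoxy)-(−)-epicatechin
Conditions: DDQ (2 equiv), 2-ethoxyethanol (5 equiv), CH2Cl2, rt
Reagents that add atoms: 2-ethoxyethanol, CCOCCO
Why: DDQ benzylic oxidation removes hydride from C4, which is activated by the ortho/para alkoxy groups of ring A, and the cation is trapped by the alcohol on the face opposite the C2 aryl and C3 hydroxyl to give the 3,4-trans ether (this centre is re-formed in step 9).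

Step 3
Reactants: 3 5,7,3′,4′-tetra-O-benzyl-4β-(2-ethoxyethoxy)-(−)-epicatechin; 4 3,4,5-tris(benzyloxy)benzoic acid
Product: 5 5,7,3′,4′-tetra-O-benzyl-4β-(2-ethoxyethoxy)-(−)-epicatechin 3-O-[3,4,5-tris(benzyloxy)benzoate]
Conditions: DCC, DMAP, CH2Cl2, 0 °C → rt
Reagents that add atoms: none
Why: Steglich esterification through the N-acylpyridinium species acylates the hindered C3 alcohol under neutral conditions that leave the acetal-like C4 ether and all stereocentres intact.

Step 4
Reactants: 6 3,4,5-tris(benzyloxy)benzaldehyde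
Product: 7 1,2,3-tris(benzyloxy)-5-ethynylbenzene
Conditions: dimethyl (1-diazo-2-oxopropyl)phosphonate, K2CO3, MeOH/THF, rt
Reagents that add atoms: dimethyl (1-diazo-2-oxopropyl)phosphonate, CC(=O)C(=[N+]=[N-])P(=O)(OC)OC
Why: Ohira–Bestmann (Seyferth–Gilbert) homologation, in which the diazomethylphosphonate anion released by methanolysis olefinates the aldehyde and loss of N2 with 1,2-shift gives the terminal alkyne without affecting the benzyl ethers.

Step 5
Reactants: 8 3,5-bis(benzyloxy)phenol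
Product: 9 4,6-bis(benzyloxy)-2-hydroxybenzaldehyde
Conditions: MgCl2, Et3N, (CH2O)n, MeCN, reflux; then 1 M HCl
Reagents that add atoms: paraformaldehyde (formaldehyde), C=O
Why: Magnesium-mediated ortho-formylation (Casnati–Skattebøl), in which the magnesium phenoxide delivers formaldehyde only to an ortho carbon and a second formaldehyde oxidises the hydroxymethyl intermediate, gives a single aldehyde because the two ortho positions of 8 are equivalent.

Step 6
Reactants: 9 4,6-bis(benzyloxy)-2-hydroxybenzaldehyde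
Product: 10 3,5-bis(benzyloxy)-2-formylphenyl tert-butyl carbonate
Conditions: Boc2O, DMAP (cat.), i-Pr2NEt (cat.), THF, 0 °C → rt
Reagents that add atoms: di-tert-butyl dicarbonate, CC(C)(C)OC(=O)OC(=O)OC(C)(C)C
Why: DMAP-catalysed acylation converts the chelated phenol into its tert-butyl carbonate, the group that later serves as the internal leaving group for ortho-quinone methide formation.

Step 7
Reactants: 10 3,5-bis(benzyloxy)-2-formylphenyl tert-butyl carbonate
Product: 11 3,5-bis(benzyloxy)-2-(hydroxymethyl)phenyl tert-butyl carbonate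
Conditions: BH3·THF, THF, 0 °C; then pH 7 buffer
Reagents that add atoms: none
Why: Borane reduces the aldehyde through a neutral borate ester rather than a free alkoxide, so the carbonate should not migrate and the O-Boc salicyl alcohol can be isolated.

Step 8
Reactants: 11 3,5-bis(benzyloxy)-2-(hydroxymethyl)phenyl tert-butyl carbonate; 7 1,2,3-tris(benzyloxy)-5-ethynylbenzene
Product: 14 3,5-bis(benzyloxy)-2-[3-(3,4,5-tris(benzyloxy)phenyl)prop-2-yn-1-yl]phenol, via arylethynylmagnesium bromide 12 (not isolated), via ortho-quinone methide 13 (not isolated)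
Conditions: 7, EtMgBr, THF, 0 °C → rt (gives 12); 11, t-BuMgCl (1.0 equiv), THF, −78 °C; then 12 (1.5 equiv), −78 °C → rt; aq. NH4Cl
Reagents that add atoms: none
Why: Anionic ortho-quinone methide generation, in which the magnesium alkoxide of 11 takes over the Boc group and expels tert-butyl carbonate to give 13, is followed by 1,4-addition of alkynyl Grignard 12 at the exocyclic methylene with rearomatisation, which places the propargyl chain exclusively ortho to the phenol.

Step 9
Reactants: 5 5,7,3′,4′-tetra-O-benzyl-4β-(2-ethoxyethoxy)-(−)-epicatechin 3-O-[3,4,5-tris(benzyloxy)benzoate]; 14 3,5-bis(benzyloxy)-2-[3-(3,4,5-tris(benzyloxy)phenyl)prop-2-yn-1-yl]phenol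
Product: 15 4β-{2-hydroxy-4,6-bis(benzyloxy)-3-[3-(3,4,5-tris(benzyloxy)phenyl)prop-2-yn-1-yl]phenyl}-5,7,3′,4′-tetra-O-benzyl-(−)-epicatechin 3-O-[3,4,5-tris(benzyloxy)benzoate]
Conditions: 14 (2 equiv), TMSOTf (0.3 equiv), CH2Cl2, −78 → −40 °C; aq. NaHCO3
Reagents that add atoms: none
Why: Lewis-acid Friedel–Crafts arylation of the flavan C4 cation, released by ionising the chelating 4-ether, should occur at the ring carbon of 14 flanked by the free hydroxyl and one benzyloxy group (the counterpart of C8 in benzylated flavan nucleophiles and less hindered than the carbon between two benzyloxy groups), with attack anti to the C2 aryl and the participating C3 gallate setting the 4β (3,4-trans) configuration.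

Step 10
Reactants: 15 alkynyl phenol (as named in step 9)
Product: 16 tert-butyldimethylsilyl ether of 15 at the D-ring phenol
Conditions: TBSOTf, 2,6-lutidine, CH2Cl2, 0 °C
Reagents that add atoms: tert-butyldimethylsilyl trifluoromethanesulfonate, CC(C)(C)[Si](C)(C)OS(=O)(=O)C(F)(F)F
Why: Silyl triflate with a hindered base silylates even a di-ortho-substituted phenol and masks the electron-rich phenol, the only free hydroxyl in 15, against the oxidant of step 12.

Step 11
Reactants: 16 silyl-protected alkyne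
Product: 17 silyl-protected (Z)-alkene, i.e. 16 with a (Z)-3-[3,4,5-tris(benzyloxy)phenyl]prop-2-en-1-yl chain
Conditions: H2 (1 atm), Lindlar catalyst, quinoline, EtOAc, rt
Reagents that add atoms: none
Why: Lindlar semihydrogenation delivers both hydrogens to one face of the alkyne on poisoned palladium and gives the Z-alkene while benzyl ethers, ester and silyl ether are not reduced.

Step 12
Reactants: 17 silyl-protected (Z)-alkene
Product: 18 silyl-protected cis-epoxide, side chain [(2R,3S)-3-(3,4,5-tris(benzyloxy)phenyl)oxiran-2-yl]methyl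
Conditions: (S,S)-Mn(salen)Cl (10 mol %), mCPBA, NMO, CH2Cl2, −78 °C
Reagents that add atoms: meta-chloroperbenzoic acid, OOC(=O)c1cccc(Cl)c1
Why: Jacobsen–Katsuki epoxidation of a cis-β-substituted styrene transfers oxygen from the Mn(V)-oxo species in a side-on approach, the (S,S)-ligand selecting the face that makes the homobenzylic carbon R and the benzylic carbon S, and the low temperature limits both the uncatalysed peracid reaction and cis-to-trans leakage.

Step 13
Reactants: 18 silyl-protected cis-epoxide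
Product: 19 free-phenol cis-epoxide, 4β-{2-hydroxy-4,6-bis(benzyloxy)-3-[((2R,3S)-3-(3,4,5-tris(benzyloxy)phenyl)oxiran-2-yl)methyl]phenyl}-5,7,3′,4′-tetra-O-benzyl-(−)-epicatechin 3-O-[3,4,5-tris(benzyloxy)benzoate]
Conditions: TBAF, AcOH, THF, 0 °C; extractive work-up, used directly
Reagents that add atoms: none
Why: Fluoride cleaves the aryl silyl ether much faster than it touches ester or epoxide, and the acetic acid buffer releases the phenol rather than the phenoxide, so base-induced exo opening of the epoxide is avoided.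

Step 14
Reactants: 19 free-phenol cis-epoxide
Product: 20 perbenzylated dimer with upper gallate and free lower C3 hydroxyl, i.e. 5,7,3′,4′-tetra-O-benzyl-(−)-epicatechin 3-O-[3,4,5-tris(benzyloxy)benzoate]-(4β→8)-5,7,3′,4′,5′-penta-O-benzyl-(−)-epigallocatechin
Conditions: PPTS (10 mol %), CH2Cl2–toluene, −20 → 0 °C; Et3N quench
Reagents that add atoms: none
Why: Hydrogen bonding or protonation of the epoxide oxygen by the weak acid polarises the benzylic C–O bond, and the phenol oxygen on C8a, held in reach by the C4a–CH2 tether, attacks that carbon from the rear in a borderline SN2 opening. The closest known reaction type is the acid-promoted intramolecular phenol opening of aryl-substituted epoxides to 2-arylchroman-3-ols. The pyran F ring closes in the 6-endo mode by forming O1–C2, because the endo carbon is the one whose developing positive charge is stabilised by the tris(benzyloxy)phenyl ring, so the 5-exo path to a dihydrobenzofuran is electronically disfavoured. The new stereocentre C2 is controlled by the epoxide: inversion at the S-configured benzylic carbon gives 2R, and since C3 keeps its oxygen and its R configuration the aryl group ends cis to the C3 hydroxyl. The step needs inversion to outrun ionisation, and this is secured by the two meta benzyloxy groups that temper the donor strength of the aryl ring together with the weak acid, the poorly ionising medium and the low temperature. The 4→8 connectivity needs no selection, because the only free phenol is the one flanked by C8 and C4a, and the C3 hydroxyl is left free for the next acylation.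

Step 15
Reactants: 20 perbenzylated dimer with free lower C3 hydroxyl; 4 3,4,5-tris(benzyloxy)benzoic acid
Product: 21 perbenzylated 3,3″-di-O-gallate (pentadeca-O-benzyl target)
Conditions: 4 (excess), DCC, DMAP, CH2Cl2, rt
Reagents that add atoms: none
Why: Steglich esterification acylates the remaining secondary alcohol, the only free hydroxyl in 20, with retention at C3.

Step 16
Reactants: 21 perbenzylated 3,3″-di-O-gallate
Product: 22 (−)-epicatechin 3-O-gallate-(4β→8)-(−)-epigallocatechin 3-O-gallate (CNP0296769.1)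
Conditions: H2 (1 atm), Pd(OH)2/C, THF/MeOH/H2O, rt
Reagents that add atoms: none
Why: Catalytic hydrogenolysis cleaves all fifteen aryl benzyl ethers while the two gallate esters, the interflavan bond and the five stereocentres are not affected under neutral conditions.

**Compound list**
1 | (−)-epicatechin, (2R,3R) | O[C@@H]1Cc2c(O)cc(O)cc2O[C@@H]1c1ccc(O)c(O)c1 | starting material
2 | 5,7,3′,4′-tetra-O-benzyl-(−)-epicatechin, (2R,3R) | O[C@@H]1Cc2c(OCc9ccccc9)cc(OCc9ccccc9)cc2O[C@@H]1c1ccc(OCc9ccccc9)c(OCc9ccccc9)c1 | intermediate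
3 | 5,7,3′,4′-tetra-O-benzyl-4β-(2-ethoxyethoxy)-(−)-epicatechin (2,3-cis, 3,4-trans) | O[C@@H]1[C@@H](OCCOCC)c2c(OCc9ccccc9)cc(OCc9ccccc9)cc2O[C@@H]1c1ccc(OCc9ccccc9)c(OCc9ccccc9)c1 | intermediate
4 | 3,4,5-tris(benzyloxy)benzoic acid | O=C(O)c1cc(OCc9ccccc9)c(OCc9ccccc9)c(OCc9ccccc9)c1 | starting material
5 | 5,7,3′,4′-tetra-O-benzyl-4β-(2-ethoxyethoxy)-(−)-epicatechin 3-O-[3,4,5-tris(benzyloxy)benzoate] | O=C(O[C@@H]1[C@@H](OCCOCC)c2c(OCc9ccccc9)cc(OCc9ccccc9)cc2O[C@@H]1c1ccc(OCc9ccccc9)c(OCc9ccccc9)c1)c1cc(OCc9ccccc9)c(OCc9ccccc9)c(OCc9ccccc9)c1 | intermediate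
6 | 3,4,5-tris(benzyloxy)benzaldehyde | O=Cc1cc(OCc9ccccc9)c(OCc9ccccc9)c(OCc9ccccc9)c1 | starting material
7 | 1,2,3-tris(benzyloxy)-5-ethynylbenzene | C#Cc1cc(OCc9ccccc9)c(OCc9ccccc9)c(OCc9ccccc9)c1 | intermediate
8 | 3,5-bis(benzyloxy)phenol | Oc1cc(OCc9ccccc9)cc(OCc9ccccc9)c1 | starting material
9 | 4,6-bis(benzyloxy)-2-hydroxybenzaldehyde | O=Cc1c(O)cc(OCc9ccccc9)cc1OCc9ccccc9 | intermediate
10 | 3,5-bis(benzyloxy)-2-formylphenyl tert-butyl carbonate | O=Cc1c(OC(=O)OC(C)(C)C)cc(OCc9ccccc9)cc1OCc9ccccc9 | intermediate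
11 | 3,5-bis(benzyloxy)-2-(hydroxymethyl)phenyl tert-butyl carbonate | OCc1c(OC(=O)OC(C)(C)C)cc(OCc9ccccc9)cc1OCc9ccccc9 | intermediate
12 | [3,4,5-tris(benzyloxy)phenyl]ethynylmagnesium bromide | Br[Mg]C#Cc1cc(OCc9ccccc9)c(OCc9ccccc9)c(OCc9ccccc9)c1 | intermediate
13 | 3,5-bis(benzyloxy)-6-methylidenecyclohexa-2,4-dien-1-one (ortho-quinone methide) | C=C1C(=O)C=C(OCc9ccccc9)C=C1OCc9ccccc9 | intermediate
14 | 3,5-bis(benzyloxy)-2-[3-(3,4,5-tris(benzyloxy)phenyl)prop-2-yn-1-yl]phenol | Oc1cc(OCc9ccccc9)cc(OCc9ccccc9)c1CC#Cc1cc(OCc9ccccc9)c(OCc9ccccc9)c(OCc9ccccc9)c1 | intermediate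
15 | 4β-{2-hydroxy-4,6-bis(benzyloxy)-3-[3-(3,4,5-tris(benzyloxy)phenyl)prop-2-yn-1-yl]phenyl}-5,7,3′,4′-tetra-O-benzyl-(−)-epicatechin 3-O-[3,4,5-tris(benzyloxy)benzoate] (2,3-cis, 3,4-trans) | O=C(O[C@@H]1[C@@H](c2c(OCc9ccccc9)cc(OCc9ccccc9)c(CC#Cc3cc(OCc9ccccc9)c(OCc9ccccc9)c(OCc9ccccc9)c3)c2O)c2c(OCc9ccccc9)cc(OCc9ccccc9)cc2O[C@@H]1c1ccc(OCc9ccccc9)c(OCc9ccccc9)c1)c1cc(OCc9ccccc9)c(OCc9ccccc9)c(OCc9ccccc9)c1 | intermediate
16 | D-ring O-tert-butyldimethylsilyl ether of 15 | O=C(O[C@@H]1[C@@H](c2c(OCc9ccccc9)cc(OCc9ccccc9)c(CC#Cc3cc(OCc9ccccc9)c(OCc9ccccc9)c(OCc9ccccc9)c3)c2O[Si](C)(C)C(C)(C)C)c2c(OCc9ccccc9)cc(OCc9ccccc9)cc2O[C@@H]1c1ccc(OCc9ccccc9)c(OCc9ccccc9)c1)c1cc(OCc9ccccc9)c(OCc9ccccc9)c(OCc9ccccc9)c1 | intermediate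
17 | (Z)-alkene from 16, side chain (Z)-3-[3,4,5-tris(benzyloxy)phenyl]prop-2-en-1-yl | O=C(O[C@@H]1[C@@H](c2c(OCc9ccccc9)cc(OCc9ccccc9)c(C/C=C\c3cc(OCc9ccccc9)c(OCc9ccccc9)c(OCc9ccccc9)c3)c2O[Si](C)(C)C(C)(C)C)c2c(OCc9ccccc9)cc(OCc9ccccc9)cc2O[C@@H]1c1ccc(OCc9ccccc9)c(OCc9ccccc9)c1)c1cc(OCc9ccccc9)c(OCc9ccccc9)c(OCc9ccccc9)c1 | intermediate
18 | silyl-protected cis-epoxide, side chain [(2R,3S)-3-(3,4,5-tris(benzyloxy)phenyl)oxiran-2-yl]methyl | O=C(O[C@@H]1[C@@H](c2c(OCc9ccccc9)cc(OCc9ccccc9)c(C[C@H]3O[C@H]3c4cc(OCc9ccccc9)c(OCc9ccccc9)c(OCc9ccccc9)c4)c2O[Si](C)(C)C(C)(C)C)c2c(OCc9ccccc9)cc(OCc9ccccc9)cc2O[C@@H]1c1ccc(OCc9ccccc9)c(OCc9ccccc9)c1)c1cc(OCc9ccccc9)c(OCc9ccccc9)c(OCc9ccccc9)c1 | intermediate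
19 | free-phenol cis-epoxide (desilylated 18; oxirane 2R,3S) | O=C(O[C@@H]1[C@@H](c2c(OCc9ccccc9)cc(OCc9ccccc9)c(C[C@H]3O[C@H]3c4cc(OCc9ccccc9)c(OCc9ccccc9)c(OCc9ccccc9)c4)c2O)c2c(OCc9ccccc9)cc(OCc9ccccc9)cc2O[C@@H]1c1ccc(OCc9ccccc9)c(OCc9ccccc9)c1)c1cc(OCc9ccccc9)c(OCc9ccccc9)c(OCc9ccccc9)c1 | intermediate
20 | tetra-O-benzyl-(−)-epicatechin 3-O-[tris(benzyloxy)benzoate]-(4β→8)-penta-O-benzyl-(−)-epigallocatechin (lower unit 2R,3R, free 3-OH) | O=C(O[C@@H]1[C@@H](c2c(OCc9ccccc9)cc(OCc9ccccc9)c3c2O[C@H](c2cc(OCc9ccccc9)c(OCc9ccccc9)c(OCc9ccccc9)c2)[C@H](O)C3)c2c(OCc9ccccc9)cc(OCc9ccccc9)cc2O[C@@H]1c1ccc(OCc9ccccc9)c(OCc9ccccc9)c1)c1cc(OCc9ccccc9)c(OCc9ccccc9)c(OCc9ccccc9)c1 | intermediate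
21 | pentadeca-O-benzyl derivative of the target (both C3 hydroxyls as tris(benzyloxy)benzoates) | O=C(O[C@@H]1[C@@H](c2c(OCc9ccccc9)cc(OCc9ccccc9)c3c2O[C@H](c2cc(OCc9ccccc9)c(OCc9ccccc9)c(OCc9ccccc9)c2)[C@H](OC(=O)c2cc(OCc9ccccc9)c(OCc9ccccc9)c(OCc9ccccc9)c2)C3)c2c(OCc9ccccc9)cc(OCc9ccccc9)cc2O[C@@H]1c1ccc(OCc9ccccc9)c(OCc9ccccc9)c1)c1cc(OCc9ccccc9)c(OCc9ccccc9)c(OCc9ccccc9)c1 | intermediate
22 | (−)-epicatechin 3-O-gallate-(4β→8)-(−)-epigallocatechin 3-O-gallate (CNP0296769.1) | O=C(O[C@@H]1[C@@H](c2c(O)cc(O)c3c2O[C@H](c2cc(O)c(O)c(O)c2)[C@H](OC(=O)c2cc(O)c(O)c(O)c2)C3)c2c(O)cc(O)cc2O[C@@H]1c1ccc(O)c(O)c1)c1cc(O)c(O)c(O)c1 | target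

**Step count and risks**

Total steps: 16. Longest linear sequence: 12 steps (from 8 through steps 5–16 to 22).

Most likely to fail, step 14. The benzylic C–O bond may ionise before the phenol attacks, which would erode the inversion and give the 2,3-trans epimer at C2, or the phenol may attack the homobenzylic carbon in the exo mode. The fallback gives up ring construction on the dimer and forms the interflavan bond between two intact flavans. It sets out from 5, which is treated under the step 9 conditions (TMSOTf, CH2Cl2, −78 °C) with an excess of 5,7,3′,4′,5′-penta-O-benzyl-(−)-epigallocatechin F1, obtained from commercial (−)-epigallocatechin with BnBr/K2CO3 in DMF. The known preference of benzylated flavan nucleophiles for C8 should give 20 directly, where the route is rejoined for steps 15 and 16.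

Second, step 12. Facial selectivity may be poor on the large substrate, and the stepwise radical pathway of the Mn-oxo transfer may leak to the trans-epoxide, which would later give a 2,3-trans lower unit. The fallback replaces catalyst control by a concerted oxidant and separation. It sets out from 17, which is epoxidised with dimethyldioxirane (acetone/CH2Cl2, −20 °C), a strictly syn oxygen transfer that can only give cis-epoxides. Because the upper unit is a single enantiomer the two products are diastereomers, and 18 is separated by chromatography on base-washed silica from the (2S,3R)-oxirane diastereomer of 18 F2. The route is rejoined at 18.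

Third, step 9. Attack may compete at the D-ring carbon para to the phenol (between the two benzyloxy groups), and the product may be arylated again because 14 cannot be used in large excess. The fallback attaches the D ring first and builds the side chain afterwards. It sets out from 5, which is coupled (TMSOTf, CH2Cl2, −78 °C) with a large excess of the simple phenol 8, in which two of the three reactive carbons lead to the desired ortho product. This should give 4β-[2-hydroxy-4,6-bis(benzyloxy)phenyl]-5,7,3′,4′-tetra-O-benzyl-(−)-epicatechin 3-O-[3,4,5-tris(benzyloxy)benzoate] F3, and any para isomer is removed at this simple stage. Magnesium-mediated ortho-formylation (MgCl2, Et3N, paraformaldehyde) then has only one ortho carbon available and gives the 3-formyl derivative F4. Addition of alkynyl Grignard 12 (3 equiv, THF, −40 → 0 °C), to which the hindered benzoate should be inert, gives the propargylic alcohol F5 as a mixture of carbinol epimers. Ionic hydrogenation (Et3SiH, TFA, CH2Cl2, −78 °C) removes the carbinol oxygen and gives 15, where the route is rejoined.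

**Further compounds**
F1 | step 14 | 5,7,3′,4′,5′-penta-O-benzyl-(−)-epigallocatechin, (2R,3R) | O[C@@H]1Cc2c(OCc9ccccc9)cc(OCc9ccccc9)cc2O[C@@H]1c1cc(OCc9ccccc9)c(OCc9ccccc9)c(OCc9ccccc9)c1
F2 | step 12 | (2S,3R)-oxirane diastereomer of 18 | O=C(O[C@@H]1[C@@H](c2c(OCc9ccccc9)cc(OCc9ccccc9)c(C[C@@H]3O[C@@H]3c4cc(OCc9ccccc9)c(OCc9ccccc9)c(OCc9ccccc9)c4)c2O[Si](C)(C)C(C)(C)C)c2c(OCc9ccccc9)cc(OCc9ccccc9)cc2O[C@@H]1c1ccc(OCc9ccccc9)c(OCc9ccccc9)c1)c1cc(OCc9ccccc9)c(OCc9ccccc9)c(OCc9ccccc9)c1
F3 | step 9 | 4β-[2-hydroxy-4,6-bis(benzyloxy)phenyl]-5,7,3′,4′-tetra-O-benzyl-(−)-epicatechin 3-O-[3,4,5-tris(benzyloxy)benzoate] | O=C(O[C@@H]1[C@@H](c2c(OCc9ccccc9)cc(OCc9ccccc9)cc2O)c2c(OCc9ccccc9)cc(OCc9ccccc9)cc2O[C@@H]1c1ccc(OCc9ccccc9)c(OCc9ccccc9)c1)c1cc(OCc9ccccc9)c(OCc9ccccc9)c(OCc9ccccc9)c1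
F4 | step 9 | 4β-[3-formyl-2-hydroxy-4,6-bis(benzyloxy)phenyl]-5,7,3′,4′-tetra-O-benzyl-(−)-epicatechin 3-O-[3,4,5-tris(benzyloxy)benzoate] | O=C(O[C@@H]1[C@@H](c2c(OCc9ccccc9)cc(OCc9ccccc9)c(C=O)c2O)c2c(OCc9ccccc9)cc(OCc9ccccc9)cc2O[C@@H]1c1ccc(OCc9ccccc9)c(OCc9ccccc9)c1)c1cc(OCc9ccccc9)c(OCc9ccccc9)c(OCc9ccccc9)c1
F5 | step 9 | 4β-{2-hydroxy-3-[1-hydroxy-3-(3,4,5-tris(benzyloxy)phenyl)prop-2-yn-1-yl]-4,6-bis(benzyloxy)phenyl}-5,7,3′,4′-tetra-O-benzyl-(−)-epicatechin 3-O-[3,4,5-tris(benzyloxy)benzoate], carbinol centre as epimer mixture | O=C(O[C@@H]1[C@@H](c2c(OCc9ccccc9)cc(OCc9ccccc9)c(C(O)C#Cc3cc(OCc9ccccc9)c(OCc9ccccc9)c(OCc9ccccc9)c3)c2O)c2c(OCc9ccccc9)cc(OCc9ccccc9)cc2O[C@@H]1c1ccc(OCc9ccccc9)c(OCc9ccccc9)c1)c1cc(OCc9ccccc9)c(OCc9ccccc9)c(OCc9ccccc9)c1
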